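**Plan**

- Retrosynthesis: the primary alcohol is traced back to a bromomethyl group and the carbinol to an aryl ketone; the C3–C4 ring bond is then cut (radical closure with bromine transfer), opening the oxolane to an acyclic α-bromo-β-alkoxy ketone; the C5–O1 ether bond is cut next (oxa-Michael addition), and last the C2–vinyl bond (Grignard addition).
- Enabling feature: in the ring O1–C2(trimethoxyphenyl)–C3(CH2OH)–C4(carbinol arm)–C5H2, the C3–C4 bond joins a carbon that is α to an aryl ketone once the carbinol is oxidized (C4) to a carbon whose CH2OH arm can be the outer end of a vinyl group on C2 (C3). An α-keto radical at C4, tethered through C5–O1–C2, therefore closes the only ring 5-exo.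
- Forward: the (R)-allylic alcohol and an aryl vinyl ketone are joined through O1–C5, bromine is placed on C4, the oxolane closes in the radical step, and the ketone and the bromide are turned into the two hydroxyl groups.
- Stereochemistry: C2 from a lipase resolution; C3 from C2 in the chair-like radical transition state (2,3-trans); C4 by equilibration α to the ketone (3,4-trans); the carbinol centre by Corey–Bakshi–Shibata reduction, with Felkin–Anh induction from C4 pointing the same way.

Key step: step 7

Remark: the oxolane is numbered O1, C2 (trimethoxyphenyl), C3 (one-carbon arm), C4 (aroyl or carbinol arm), C5 (CH2) throughout. The target is (2R,3S,4R) with an (S)-carbinol and all ring neighbours trans; in the halomethyl compounds C3 reads R only because the halogen changes the priority order.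

**Route**

Step 1
Reactants: 1 3,4,5-trimethoxybenzaldehyde; 2 vinylmagnesium bromide
Product: 3 rac-1-(3,4,5-trimethoxyphenyl)prop-2-en-1-ol
Conditions: CH2=CHMgBr (1.2 equiv), THF, 0 °C to rt; aq. NH4Cl
Reagents that add atoms: none
Why: Grignard addition of the vinyl nucleophile to a non-enolizable aromatic aldehyde should give the racemic allylic alcohol cleanly.

Step 2
Reactants: 3 rac-1-(3,4,5-trimethoxyphenyl)prop-2-en-1-ol
Product: 4 (1R)-1-(3,4,5-trimethoxyphenyl)prop-2-en-1-yl acetate
Conditions: immobilized Candida antarctica lipase B (Novozym 435), vinyl acetate (3 equiv), t-BuOMe, 30 °C, stopped near half conversion; chromatography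
Reagents that add atoms: vinyl acetate, CC(=O)OC=C
Why: Lipase-catalysed kinetic resolution by irreversible transesterification, in which the enzyme is expected to acylate the enantiomer that places the aryl group in its large pocket and the vinyl group in its medium pocket, that is the (R)-alcohol, and to leave the (S)-alcohol unchanged.

Step 3
Reactants: 4 (1R)-1-(3,4,5-trimethoxyphenyl)prop-2-en-1-yl acetate
Product: 5 (1R)-1-(3,4,5-trimethoxyphenyl)prop-2-en-1-ol
Conditions: K2CO3 (0.2 equiv), MeOH, 0 °C to rt
Reagents that add atoms: none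
Why: Base-catalysed methanolysis (transesterification) cleaves the ester at the acyl carbon, so the C–O bond of the stereocentre is untouched and the configuration is kept.

Step 4
Reactants: 6 3,4-dimethoxyacetophenone
Product: 8 1-(3,4-dimethoxyphenyl)prop-2-en-1-one, via Mannich base 7 (not isolated)
Conditions: (CH2O)n (2 equiv), i-Pr2NH·CF3CO2H (1 equiv), CF3CO2H (0.1 equiv), THF, reflux; product stored cold over 2,6-di-tert-butyl-4-methylphenol and used at once
Reagents that add atoms: formaldehyde (as paraformaldehyde), C=O; diisopropylammonium trifluoroacetate, CC(C)[NH2+]C(C)C.[O-]C(=O)C(F)(F)F (its nitrogen is held only in 7)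
Why: Mannich reaction of the methyl ketone with the iminium ion from formaldehyde and the amine salt, followed in the same flask by elimination of the amine from the β-amino ketone (direct α-methylenation), should give the aryl vinyl ketone.

Step 5
Reactants: 5 (1R)-1-(3,4,5-trimethoxyphenyl)prop-2-en-1-ol; 8 1-(3,4-dimethoxyphenyl)prop-2-en-1-one
Product: 9 1-(3,4-dimethoxyphenyl)-3-{[(1R)-1-(3,4,5-trimethoxyphenyl)prop-2-en-1-yl]oxy}propan-1-one
Conditions: PMe3 (10 mol %), THF, 0 °C to rt, 8 (1.5 equiv) added slowly
Reagents that add atoms: none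
Why: Phosphine-catalysed oxa-Michael addition (hydroalkoxylation), in which the phosphonium enolate formed from PMe3 and the enone deprotonates the alcohol and the alkoxide adds to the unsubstituted β-carbon under nearly neutral conditions that leave the C2 stereocentre untouched.

Step 6
Reactants: 9 1-(3,4-dimethoxyphenyl)-3-{[(1R)-1-(3,4,5-trimethoxyphenyl)prop-2-en-1-yl]oxy}propan-1-one
Product: 11 2-bromo-1-(3,4-dimethoxyphenyl)-3-{[(1R)-1-(3,4,5-trimethoxyphenyl)prop-2-en-1-yl]oxy}propan-1-one (both epimers at the brominated carbon), via silyl enol ether 10 (not isolated)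
Conditions: LiN(SiMe3)2 (1.1 equiv) and Me3SiCl (1.5 equiv) premixed, THF, −78 °C; then N-bromosuccinimide (1.1 equiv), −78 °C; pH 7 buffer
Reagents that add atoms: N-bromosuccinimide, O=C1CCC(=O)N1Br; chlorotrimethylsilane, C[Si](C)(C)Cl (its silyl group is held only in 10)
Why: Kinetic deprotonation with in situ silylation traps the enolate as its (Z)-trimethylsilyl enol ether before the β-alkoxide can be expelled, and electrophilic bromination of this enol ether by N-bromosuccinimide is far faster than attack on the isolated vinyl group or the trimethoxyphenyl ring.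

Step 7
Reactants: 11 2-bromo-1-(3,4-dimethoxyphenyl)-3-{[(1R)-1-(3,4,5-trimethoxyphenyl)prop-2-en-1-yl]oxy}propan-1-one (both epimers)
Product: 12 (2R,3R)-3-(bromomethyl)-4-(3,4-dimethoxybenzoyl)-2-(3,4,5-trimethoxyphenyl)oxolane (2,3-trans, both C4 epimers)
Conditions: CuBr (10 mol %), tris(2-pyridylmethyl)amine (10 mol %), degassed CH2Cl2 (0.05 M), rt to 40 °C; filtration through neutral alumina
Reagents that add atoms: none
Why: CuBr bound to tris(2-pyridylmethyl)amine abstracts the bromine atom of 11 (either epimer, because the radical is planar), the electrophilic α-keto radical adds to the inner carbon of the vinyl group, and the primary radical takes bromine back from the CuBr2 complex, which returns the monovalent copper. The closest known reaction type is the copper-catalysed atom-transfer (Kharasch-type) radical cyclization of α-halo carbonyl compounds onto unactivated alkenes. The oxolane closes in the 5-exo-trig mode by forming the C3–C4 bond. C3 is controlled by C2, since the trimethoxyphenyl group sits pseudo-equatorial in the chair-like transition state and the bromomethyl arm should therefore come out trans to it, whereas C4 derives from a planar radical carbon, is not expected to be controlled and is left to step 8. The step needs 5-exo over 6-endo closure, which the unsubstituted alkene terminus and the short 3-oxa tether secure, and activation of the α-keto C–Br bond only, which the much stronger primary C–Br bond of the product secures. The amine-ligated copper works without added base, so the β-alkoxy group should not be lost by elimination.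

Step 8
Reactants: 12 (2R,3R)-3-(bromomethyl)-4-(3,4-dimethoxybenzoyl)-2-(3,4,5-trimethoxyphenyl)oxolane (both C4 epimers)
Product: 13 (2R,3R,4R)-3-(bromomethyl)-4-(3,4-dimethoxybenzoyl)-2-(3,4,5-trimethoxyphenyl)oxolane (all-trans)
Conditions: 1,8-diazabicyclo[5.4.0]undec-7-ene (DBU, 0.3 equiv), toluene, 0 °C to rt; AcOH, then pH 7 buffer
Reagents that add atoms: none
Why: Base-mediated epimerization through the enolate α to the aryl ketone should funnel both C4 epimers to the thermodynamically preferred isomer with the aroyl group trans to the bromomethyl arm, the amidine being weak enough that reprotonation of the transient enolate should outrun its alkylation by the neighbouring bromide.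

Step 9
Reactants: 13 (2R,3R,4R)-3-(bromomethyl)-4-(3,4-dimethoxybenzoyl)-2-(3,4,5-trimethoxyphenyl)oxolane
Product: 14 (2R,3R,4R)-3-(bromomethyl)-4-[(S)-(3,4-dimethoxyphenyl)(hydroxy)methyl]-2-(3,4,5-trimethoxyphenyl)oxolane
Conditions: 2-methyl-CBS-oxazaborolidine, that is 1-methyl-3,3-diphenyltetrahydro-1H,3H-pyrrolo[1,2-c][1,3,2]oxazaborole (0.5 equiv, whichever enantiomer gives the (S)-carbinol), BH3·SMe2 (1.2 equiv), THF, −20 °C; MeOH
Reagents that add atoms: none
Why: Corey–Bakshi–Shibata reduction, in which the oxazaborolidine of the appropriate handedness should deliver hydride to the ketone face that gives the (S)-carbinol (aryl as the large group), while the Felkin–Anh preference of the C4 stereocentre (branched C3 as the large substituent anti to hydride) points the same way.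

Step 10
Reactants: 14 (2R,3R,4R)-3-(bromomethyl)-4-[(S)-(3,4-dimethoxyphenyl)(hydroxy)methyl]-2-(3,4,5-trimethoxyphenyl)oxolane
Product: 16 (2R,3S,4R)-4-[(S)-(3,4-dimethoxyphenyl)(hydroxy)methyl]-3-(hydroxymethyl)-2-(3,4,5-trimethoxyphenyl)oxolane (CNP0172668.1), via hydroxy acetate 15 (not isolated)
Conditions: CsOAc (3 equiv), 18-crown-6 (0.2 equiv), DMF, 60 °C; then MeOH, K2CO3 (0.2 equiv), rt; neutral work-up
Reagents that add atoms: cesium acetate, CC(=O)[O-].[Cs+]
Why: SN2 displacement of the primary bromide by acetate followed by methanolysis of the acetate touches no stereocentre, and the free carbinol should not compete as an internal nucleophile because closure onto the trans-disposed arm would give a strained trans-fused dioxabicyclo[3.3.0]octane.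

**Compound list**

1 | 3,4,5-trimethoxybenzaldehyde | COc1cc(C=O)cc(OC)c1OC | starting material
2 | vinylmagnesium bromide | C=C[Mg]Br | starting material
3 | rac-1-(3,4,5-trimethoxyphenyl)prop-2-en-1-ol | C=CC(O)c1cc(OC)c(OC)c(OC)c1 | intermediate
4 | (1R)-1-(3,4,5-trimethoxyphenyl)prop-2-en-1-yl acetate | C=C[C@@H](OC(C)=O)c1cc(OC)c(OC)c(OC)c1 | intermediate
5 | (1R)-1-(3,4,5-trimethoxyphenyl)prop-2-en-1-ol | C=C[C@@H](O)c1cc(OC)c(OC)c(OC)c1 | intermediate
6 | 3,4-dimethoxyacetophenone | CC(=O)c1ccc(OC)c(OC)c1 | starting material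
7 | 3-(diisopropylamino)-1-(3,4-dimethoxyphenyl)propan-1-one (Mannich base) | COc1ccc(cc1OC)C(=O)CCN(C(C)C)C(C)C | intermediate (not isolated)
8 | 1-(3,4-dimethoxyphenyl)prop-2-en-1-one | COc1ccc(cc1OC)C(=O)C=C | intermediate
9 | 1-(3,4-dimethoxyphenyl)-3-{[(1R)-1-(3,4,5-trimethoxyphenyl)prop-2-en-1-yl]oxy}propan-1-one | COc1ccc(cc1OC)C(=O)CCO[C@@H](c2cc(OC)c(OC)c(OC)c2)C=C | intermediate
10 | {[(1Z)-1-(3,4-dimethoxyphenyl)-3-{[(1R)-1-(3,4,5-trimethoxyphenyl)prop-2-en-1-yl]oxy}prop-1-en-1-yl]oxy}trimethylsilane | COc1ccc(cc1OC)/C(O[Si](C)(C)C)=C/CO[C@@H](c2cc(OC)c(OC)c(OC)c2)C=C | intermediate (not isolated)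
11 | 2-bromo-1-(3,4-dimethoxyphenyl)-3-{[(1R)-1-(3,4,5-trimethoxyphenyl)prop-2-en-1-yl]oxy}propan-1-one, both epimers at the brominated carbon | COc1ccc(cc1OC)C(=O)C(Br)CO[C@@H](c2cc(OC)c(OC)c(OC)c2)C=C | intermediate
12 | (2R,3R)-3-(bromomethyl)-4-(3,4-dimethoxybenzoyl)-2-(3,4,5-trimethoxyphenyl)oxolane, both C4 epimers | COc1ccc(cc1OC)C(=O)C2CO[C@@H](c3cc(OC)c(OC)c(OC)c3)[C@@H]2CBr | intermediate
13 | (2R,3R,4R)-3-(bromomethyl)-4-(3,4-dimethoxybenzoyl)-2-(3,4,5-trimethoxyphenyl)oxolane | COc1ccc(cc1OC)C(=O)[C@H]2CO[C@@H](c3cc(OC)c(OC)c(OC)c3)[C@@H]2CBr | intermediate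
14 | (2R,3R,4R)-3-(bromomethyl)-4-[(S)-(3,4-dimethoxyphenyl)(hydroxy)methyl]-2-(3,4,5-trimethoxyphenyl)oxolane | COc1ccc([C@@H](O)[C@H]2CO[C@@H](c3cc(OC)c(OC)c(OC)c3)[C@@H]2CBr)cc1OC | intermediate
15 | [(2R,3S,4R)-4-[(S)-(3,4-dimethoxyphenyl)(hydroxy)methyl]-2-(3,4,5-trimethoxyphenyl)oxolan-3-yl]methyl acetate | COc1ccc([C@@H](O)[C@H]2CO[C@@H](c3cc(OC)c(OC)c(OC)c3)[C@@H]2COC(C)=O)cc1OC | intermediate (not isolated)
16 | (2R,3S,4R)-4-[(S)-(3,4-dimethoxyphenyl)(hydroxy)methyl]-3-(hydroxymethyl)-2-(3,4,5-trimethoxyphenyl)oxolane | COc1ccc([C@@H](O)[C@H]2CO[C@@H](c3cc(OC)c(OC)c(OC)c3)[C@@H]2CO)cc1OC | target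

**Count and risks**

Total steps: 10. Longest linear sequence: 9 steps (steps 1–3 and 5–10 from 3,4,5-trimethoxybenzaldehyde); step 4 is the side branch.

Steps most likely to fail:

Step 7. The copper catalyst may stall as divalent copper builds up. The α-keto radical may be reduced to an enolate that expels the β-alkoxide. The chair preference may give too little 2,3-trans selectivity at the reaction temperature. The fallback is an iodine atom-transfer radical chain with no redox metal, run cold. Setting out from 11, Finkelstein exchange (NaI, acetone, rt, dark) would give the α-iodo ketone 2-iodo-1-(3,4-dimethoxyphenyl)-3-{[(1R)-1-(3,4,5-trimethoxyphenyl)prop-2-en-1-yl]oxy}propan-1-one F1. Its weak C–I bond sustains a chain started by Et3B and a trace of air in CH2Cl2 at 0 °C or below, and the same 5-exo closure should give (2R,3R)-3-(iodomethyl)-4-(3,4-dimethoxybenzoyl)-2-(3,4,5-trimethoxyphenyl)oxolane F2 as its C4 epimers. Equilibration as in step 8 should give the all-trans iodide (2R,3R,4R)-3-(iodomethyl)-4-(3,4-dimethoxybenzoyl)-2-(3,4,5-trimethoxyphenyl)oxolane F3. Reduction as in step 9 should give the iodo alcohol (2R,3R,4R)-4-[(S)-(3,4-dimethoxyphenyl)(hydroxy)methyl]-3-(iodomethyl)-2-(3,4,5-trimethoxyphenyl)oxolane F4. CsOAc in DMF would then displace iodide to reach 15, where the route is rejoined.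

Step 5. Oligomerization of the aryl vinyl ketone under the nucleophilic catalyst may outrun addition of the hindered secondary alcohol, and the addition may revert. The fallback builds the ketone after the ether. Setting out from 5, cyanoethylation with acrylonitrile (catalytic benzyltrimethylammonium hydroxide, rt), an oxa-Michael addition to an acceptor that does not oligomerize under these conditions, should give 3-{[(1R)-1-(3,4,5-trimethoxyphenyl)prop-2-en-1-yl]oxy}propanenitrile F5. Addition of 3,4-(MeO)2C6H3MgBr (THF, 0 °C to rt) would give the ketimine 1-(3,4-dimethoxyphenyl)-3-{[(1R)-1-(3,4,5-trimethoxyphenyl)prop-2-en-1-yl]oxy}propan-1-imine F6, which cold dilute aqueous HCl should hydrolyse to 9, where the route is rejoined; step 4 is then not needed.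

Step 8. Alkylation of the enolate by the neighbouring bromomethyl group (cyclopropane formation), or ring opening by β-elimination of O1, may compete with the epimerization. The fallback changes the order so that no leaving group sits next to the enolizable carbon. Setting out from 12, the bromide is displaced first (CsOAc, 18-crown-6, DMF, 50 °C) to give (2R,3S)-3-(acetoxymethyl)-4-(3,4-dimethoxybenzoyl)-2-(3,4,5-trimethoxyphenyl)oxolane F7 as its C4 epimers. DBU equilibration should then give the all-trans acetoxy ketone (2R,3S,4R)-3-(acetoxymethyl)-4-(3,4-dimethoxybenzoyl)-2-(3,4,5-trimethoxyphenyl)oxolane F8. The reduction of step 9 applied to F8 would give 15, where the route is rejoined for the methanolysis.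

Further compounds
F1 | step 7 | 2-iodo-1-(3,4-dimethoxyphenyl)-3-{[(1R)-1-(3,4,5-trimethoxyphenyl)prop-2-en-1-yl]oxy}propan-1-one, both epimers at the iodinated carbon | COc1ccc(cc1OC)C(=O)C(I)CO[C@@H](c2cc(OC)c(OC)c(OC)c2)C=C
F2 | step 7 | (2R,3R)-3-(iodomethyl)-4-(3,4-dimethoxybenzoyl)-2-(3,4,5-trimethoxyphenyl)oxolane, both C4 epimers | COc1ccc(cc1OC)C(=O)C2CO[C@@H](c3cc(OC)c(OC)c(OC)c3)[C@@H]2CI
F3 | step 7 | (2R,3R,4R)-3-(iodomethyl)-4-(3,4-dimethoxybenzoyl)-2-(3,4,5-trimethoxyphenyl)oxolane | COc1ccc(cc1OC)C(=O)[C@H]2CO[C@@H](c3cc(OC)c(OC)c(OC)c3)[C@@H]2CI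
F4 | step 7 | (2R,3R,4R)-4-[(S)-(3,4-dimethoxyphenyl)(hydroxy)methyl]-3-(iodomethyl)-2-(3,4,5-trimethoxyphenyl)oxolane | COc1ccc([C@@H](O)[C@H]2CO[C@@H](c3cc(OC)c(OC)c(OC)c3)[C@@H]2CI)cc1OC
F5 | step 5 | 3-{[(1R)-1-(3,4,5-trimethoxyphenyl)prop-2-en-1-yl]oxy}propanenitrile | N#CCCO[C@@H](c1cc(OC)c(OC)c(OC)c1)C=C
F6 | step 5 | 1-(3,4-dimethoxyphenyl)-3-{[(1R)-1-(3,4,5-trimethoxyphenyl)prop-2-en-1-yl]oxy}propan-1-imine | COc1ccc(cc1OC)C(=N)CCO[C@@H](c2cc(OC)c(OC)c(OC)c2)C=C
F7 | step 8 | (2R,3S)-3-(acetoxymethyl)-4-(3,4-dimethoxybenzoyl)-2-(3,4,5-trimethoxyphenyl)oxolane, both C4 epimers | COc1ccc(cc1OC)C(=O)C2CO[C@@H](c3cc(OC)c(OC)c(OC)c3)[C@@H]2COC(C)=O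
F8 | step 8 | (2R,3S,4R)-3-(acetoxymethyl)-4-(3,4-dimethoxybenzoyl)-2-(3,4,5-trimethoxyphenyl)oxolane | COc1ccc(cc1OC)C(=O)[C@H]2CO[C@@H](c3cc(OC)c(OC)c(OC)c3)[C@@H]2COC(C)=O
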